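**Strategy.** Rings D and E are disconnected together: the C7–C7′ bond of ring D and the C1′–C2′ bond of ring E (primed atoms: C1′ spiro carbon, C2′ its ring-E CH2, C5′/C6′ cyclopropane CH/CH2, C7′ carbinol carbon). One Lewis-acid operation contracts an aryl-substituted epoxybicyclo[4.1.0]heptane to the spiro aldehyde and lets C7 of a C6 silyl enol ether add to it. The step exploits quaternary C1′, bonded to C14 on the ring-E face of C6′ and lying peri to nucleophilic C7 beside the C6 carbonyl. Its precursor is the 5β (A/B-cis) 11,12-dibenzyloxyabietane 6-TBS enol ether carrying at C14 the epoxide, anti to the cyclopropane CH2, of a 6-isopropylbicyclo[4.1.0]hept-2-en-2-yl group.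

Key step: step 18

Labels: abietane numbering (C1–C20) for the diterpene. C1′–C7′ (C3′ = second ring-E CH2, C4′ = isopropyl-bearing cyclopropane carbon) denote the same seven carbons in every intermediate from 19 on. Compounds 14–18 are named with their own IUPAC locants.

Assumption: the 5β (A/B-cis) 6-ketone is taken to be the thermodynamically favoured C5 epimer of 6-oxoabieta-8,11,13-trienes, as the ring fusion of the target itself suggests.

Design choices: C5 is equilibrated at the tricyclic bromo ketone, before the coupling, so that no base meets the β-hydroxy ketone formed in the key step. The catechol is carried as its dibenzyl ether, so that it is released by neutral hydrogenolysis and not by a Lewis acid.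

**Route**

Step 1
Reactants: 1 carnosic acid
Product: 2 benzyl 11,12-bis(benzyloxy)abieta-8,11,13-trien-20-oate (5α-H, C20 β, as in 1)
Conditions: BnBr, K2CO3, Bu4NI (cat.), DMF, 60 °C, Ar
Reagents that add atoms: benzyl bromide, BrCc1ccccc1
Why: Williamson-type O-alkylation of the carboxylate and both phenoxides (SN2 at benzyl), run under argon because the free catechol autoxidises in base; no stereocentre is touched.

Step 2
Reactants: 2 benzyl 11,12-bis(benzyloxy)abieta-8,11,13-trien-20-oate
Product: 3 11,12-bis(benzyloxy)abieta-8,11,13-trien-20-ol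
Conditions: LiAlH4, THF, reflux; H2O, aq NaOH
Reagents that add atoms: none
Why: hydride reduction of the hindered neopentyl ester to the primary alcohol; aryl benzyl ethers are inert to LiAlH4.

Step 3
Reactants: 3 11,12-bis(benzyloxy)abieta-8,11,13-trien-20-ol
Product: 4 11,12-bis(benzyloxy)abieta-8,11,13-trien-20-al
Conditions: Dess–Martin periodinane, NaHCO3, CH2Cl2, rt
Reagents that add atoms: none
Why: Dess–Martin oxidation stops cleanly at the non-enolisable neopentyl aldehyde.

Step 4
Reactants: 4 11,12-bis(benzyloxy)abieta-8,11,13-trien-20-al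
Product: 5 11,12-bis(benzyloxy)abieta-8,11,13-triene (5α-H, 10β-CH3)
Conditions: N2H4·H2O, KOH, diethylene glycol, 130 → 200 °C
Reagents that add atoms: none
Why: Wolff–Kishner reduction (Huang–Minlon procedure) takes C20 from CHO to CH3 through a carbanion, which avoids the C20 cation or radical that would trigger a 1,2-aryl shift and ring expansion; aryl benzyl ethers tolerate hot alkali.

Step 5
Reactants: 5 11,12-bis(benzyloxy)abieta-8,11,13-triene
Product: 6 14-bromo-11,12-bis(benzyloxy)abieta-8,11,13-triene
Conditions: NBS, MeCN, 0 °C → rt, dark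
Reagents that add atoms: N-bromosuccinimide, O=C1CCC(=O)N1Br
Why: electrophilic aromatic bromination at C14, the only free position of ring C and para to the C11 oxygen; polar conditions in the dark disfavour radical benzylic bromination.

Step 6
Reactants: 6 14-bromo-11,12-bis(benzyloxy)abieta-8,11,13-triene
Product: 7 14-bromo-11,12-bis(benzyloxy)abieta-6,8,11,13-tetraene
Conditions: DDQ, 1,4-dioxane, 80 °C
Reagents that add atoms: none
Why: DDQ dehydrogenation by hydride abstraction from benzylic C7 (para to the C12 oxygen) and loss of H6; further aromatisation is blocked by quaternary C10.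

Step 7
Reactants: 7 14-bromo-11,12-bis(benzyloxy)abieta-6,8,11,13-tetraene
Product: 9 14-bromo-11,12-bis(benzyloxy)-5α-abieta-8,11,13-trien-6-one, via 6α,7α-epoxide 8 (not isolated)
Conditions: dimethyldioxirane (acetone solution), CH2Cl2, 0 °C; evaporate; ZnI2 (10 mol %), toluene, rt
Reagents that add atoms: dimethyldioxirane, CC1(C)OO1
Why: epoxidation on the α face (away from the axial C20 methyl), then Meinwald rearrangement in which the benzylic C7–O bond ionises and a 1,2-hydride shift from C6 gives the 6-ketone, the standard route from dihydronaphthalene oxides to β-tetralones; C5 is untouched.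

Step 8
Reactants: 9 14-bromo-11,12-bis(benzyloxy)-5α-abieta-8,11,13-trien-6-one
Product: 10 14-bromo-11,12-bis(benzyloxy)-5β-abieta-8,11,13-trien-6-one (A/B cis; 5-H syn to the C20 methyl)
Conditions: NaOMe, MeOH/THF, 50 °C, degassed, Ar
Reagents that add atoms: none
Why: reversible enolisation toward C5 places the ring fusion under thermodynamic control, and the cis ketone should be favoured because it removes the eclipsing of the equatorial C4 methyl with the C6 carbonyl and the 1,3-diaxial C4/C10 methyl pair of the trans form; oxygen is excluded because the C7 enolate autoxidises.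

Step 9
Reactants: 11 3-ethoxycyclohex-2-en-1-one; 12 isopropylmagnesium chloride
Product: 13 3-(propan-2-yl)cyclohex-2-en-1-one
Conditions: iPrMgCl, THF, 0 °C → rt; then 1 M HCl, rt
Reagents that add atoms: isopropylmagnesium chloride (12), CC(C)[Mg]Cl
Why: Stork–Danheiser sequence, 1,2-addition to the vinylogous ester followed by acid hydrolysis and dehydration to the transposed enone.

Step 10
Reactants: 13 3-(propan-2-yl)cyclohex-2-en-1-one
Product: 14 (R)-3-(propan-2-yl)cyclohex-2-en-1-ol
Conditions: (S)-2-methyl-CBS-oxazaborolidine (10 mol %), BH3·SMe2, THF, −30 °C; MeOH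
Reagents that add atoms: none
Why: Corey–Bakshi–Shibata reduction with the alkenyl flank as the large group delivers hydride to give the (R)-carbinol; any minor enantiomer becomes a separable diastereomer after step 15.

Step 11
Reactants: 14 (R)-3-(propan-2-yl)cyclohex-2-en-1-ol
Product: 15 (1S,2R,6R)-6-(propan-2-yl)bicyclo[4.1.0]heptan-2-ol (OH syn to the cyclopropane CH2)
Conditions: Et2Zn, CH2I2, CH2Cl2, 0 °C
Reagents that add atoms: diiodomethane, ICI
Why: hydroxyl-directed Simmons–Smith cyclopropanation (Furukawa conditions); the zinc alkoxide delivers CH2 to the alkene face syn to oxygen, which sets both cyclopropane stereocentres from the carbinol.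

Step 12
Reactants: 15 (1S,2R,6R)-6-(propan-2-yl)bicyclo[4.1.0]heptan-2-ol
Product: 16 (1S,6R)-6-(propan-2-yl)bicyclo[4.1.0]heptan-2-one
Conditions: Dess–Martin periodinane, NaHCO3, CH2Cl2, rt
Reagents that add atoms: none
Why: Dess–Martin oxidation removes the relay stereocentre under buffered conditions that leave the cyclopropyl ketone intact.

Step 13
Reactants: 16 (1S,6R)-6-(propan-2-yl)bicyclo[4.1.0]heptan-2-one
Product: 17 (1S,6R)-6-(propan-2-yl)bicyclo[4.1.0]hept-2-en-2-yl trifluoromethanesulfonate
Conditions: KN(SiMe3)2, THF, −78 °C; PhNTf2, −78 → 0 °C; aq NH4Cl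
Reagents that add atoms: N-phenylbis(trifluoromethanesulfonimide), O=S(=O)(N(c1ccccc1)S(=O)(=O)C(F)(F)F)C(F)(F)F
Why: enolate O-triflation; enolisation can only go toward the C3 methylene, because the alternative would place a double bond at the cyclopropane bridgehead.

Step 14
Reactants: 17 (1S,6R)-6-(propan-2-yl)bicyclo[4.1.0]hept-2-en-2-yl trifluoromethanesulfonate
Product: 18 4,4,5,5-tetramethyl-2-[(1R,6R)-6-(propan-2-yl)bicyclo[4.1.0]hept-2-en-2-yl]-1,3,2-dioxaborolane (same spatial arrangement as 16 and 17; the C1 descriptor changes only through priority)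
Conditions: B2pin2, PdCl2(dppf) (3 mol %), KOAc, 1,4-dioxane, 80 °C
Reagents that add atoms: bis(pinacolato)diboron, CC1(C)OB(OC1(C)C)B1OC(C)(C)C(C)(C)O1
Why: Miyaura borylation of an alkenyl triflate, with retention of the alkene position and no effect on the cyclopropane.

Step 15
Reactants: 10 14-bromo-11,12-bis(benzyloxy)-5β-abieta-8,11,13-trien-6-one; 18 alkenyl pinacol boronate
Product: 19 11,12-bis(benzyloxy)-14-[(1S,6R)-6-(propan-2-yl)bicyclo[4.1.0]hept-2-en-2-yl]-5β-abieta-8,11,13-trien-6-one (alkene C1′=C7′)
Conditions: Pd(OAc)2 (5 mol %), SPhos (10 mol %), K3PO4, toluene/H2O (10:1), 80 °C, degassed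
Reagents that add atoms: none
Why: Suzuki–Miyaura coupling in which a bulky dialkylbiarylphosphine allows oxidative addition and transmetalation at the doubly ortho-flanked bromide; C5 is already in its equilibrium configuration, so the basic medium cannot scramble it.

Step 16
Reactants: 19 alkenyl arene 6-ketone
Product: 20 epoxy ketone (19 with the C1′–C7′ epoxide on the face opposite the cyclopropane CH2, C6′)
Conditions: dimethyldioxirane (acetone solution), CH2Cl2, −20 → 0 °C; evaporate, use crude
Reagents that add atoms: dimethyldioxirane, CC1(C)OO1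
Why: electrophilic epoxidation of the only alkene, anti to the fused cyclopropane CH2 as in 2-carene-type bicyclo[4.1.0]hept-2-enes and through the rotamer about C14–C1′ that turns the isopropyl group away from the attacked face; the neutral oxidant with volatile by-product spares the acid-labile aryl epoxide.

Step 17
Reactants: 20 epoxy ketone
Product: 21 key-step precursor, the C6 tert-butyldimethylsilyl enol ether (C6=C7) of 20, 5β-H retained
Conditions: KN(SiMe3)2, THF, −78 °C; TBSCl, DMPU, −78 → 0 °C
Reagents that add atoms: tert-butyldimethylsilyl chloride, CC(C)(C)[Si](C)(C)Cl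
Why: silyl enol ether formation; kinetic and thermodynamic deprotonation coincide at benzylic C7, the hindered amide base does not open the epoxide, and C5 is not enolised.

Step 18
Reactants: 21 epoxide C6 silyl enol ether
Product: 23 hexacyclic 7′α-hydroxy 6-ketone dibenzyl ether (key-step product; 5β-H; 7α-H; C14 syn to C6′ on ring E), via boron-bound spiro aldehyde 22 (not isolated)
Conditions: BF3·OEt2 (1.5 equiv), 2,6-di-tert-butyl-4-methylpyridine (0.2 equiv), CH2Cl2, −78 °C; aq NaHCO3 at −78 °C
Reagents that add atoms: none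
Why: BF3 binds the epoxide oxygen and the C1′–O bond ionises, C1′ being tertiary, benzylic and cyclopropylcarbinyl, while the C7′–C2′ ring bond shifts to C1′ on the face opposite the departing oxygen and leaves C7′ as the boron-bound aldehyde 22; C7 of the silyl enol ether, held peri to this aldehyde, then adds to it and fluoride transfer to silicon ends the sequence. The closest known reactions are the Lewis-acid (Meinwald-type) contraction of 1-arylcyclohexene oxides to 1-arylcyclopentanecarbaldehydes and the BF3-promoted Mukaiyama aldol, here run one after the other in the same flask. Ring E is formed by the 1,2-shift (six- to five-membered contraction) and ring D by a 5-exo-trig closure with the enol double bond exocyclic to the new ring. C1′ is controlled by the epoxide face fixed in step 16 together with inversion at the migration terminus, which places C14 syn to C6′; C7′ is controlled by an open transition state in which the boron-bound oxygen turns to the α side, next to the tied-back C5′–H and away from C6; C7 (expected 7α-H) is of no consequence because it becomes sp2 in step 20. The step needs the C–C shift to outrun the 1,2-hydride shift from C7′ and the opening of the cyclopropylcarbinyl cation: in the contact ion pair the oxygen still covers the face it left, the C7′–H lies near the nodal plane of C1′ while the C7′–C2′ bond can reach its rear lobe, and −78 °C keeps the cation short-lived. The hindered pyridine removes traces of protic acid that would cleave the enol ether.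

Step 19
Reactants: 23 hexacyclic hydroxy ketone dibenzyl ether
Product: 24 hexacyclic 11,12-catechol (23 with both benzyl groups removed)
Conditions: H2 (1 atm), 10% Pd/C, EtOAc, rt; filter under Ar
Reagents that add atoms: none
Why: hydrogenolysis of the two aryl benzyl ethers under neutral conditions; the ketone, the non-benzylic carbinol and the unconjugated cyclopropane are inert, and neither a Lewis acid nor a base is present to dehydrate or retro-aldolise the β-hydroxy ketone.

Step 20
Reactants: 24 hexacyclic 11,12-catechol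
Product: 26 CNP0178265.2 (target quinone methide), via 11,12-o-quinone 25 (not isolated)
Conditions: Ag2O, Et2O, rt, dark; filter through Celite
Reagents that add atoms: none
Why: two-electron oxidation of the catechol to the o-quinone, which tautomerises by loss of the C7–H (α to the C6 ketone and vinylogous to the quinone carbonyl) to the 11-hydroxy quinone methide, the known behaviour of 11,12-dihydroxy-6-oxoabietatrienes; C7 becomes sp2 and the other five stereocentres are untouched.

**Compound list**

1 | carnosic acid (11,12-dihydroxyabieta-8,11,13-trien-20-oic acid) | CC(C)C1=C(C(=C2C(=C1)CC[C@@H]3[C@@]2(CCCC3(C)C)C(=O)O)O)O | starting material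
2 | benzyl 11,12-bis(benzyloxy)abieta-8,11,13-trien-20-oate | CC(C)c1cc2CC[C@H]3C(C)(C)CCC[C@]3(C(=O)OCc3ccccc3)c2c(OCc2ccccc2)c1OCc1ccccc1 | intermediate
3 | 11,12-bis(benzyloxy)abieta-8,11,13-trien-20-ol | CC(C)c1cc2CC[C@H]3C(C)(C)CCC[C@]3(CO)c2c(OCc2ccccc2)c1OCc1ccccc1 | intermediate
4 | 11,12-bis(benzyloxy)abieta-8,11,13-trien-20-al | CC(C)c1cc2CC[C@H]3C(C)(C)CCC[C@]3(C=O)c2c(OCc2ccccc2)c1OCc1ccccc1 | intermediate
5 | 11,12-bis(benzyloxy)abieta-8,11,13-triene | CC(C)c1cc2CC[C@H]3C(C)(C)CCC[C@]3(C)c2c(OCc2ccccc2)c1OCc1ccccc1 | intermediate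
6 | 14-bromo-11,12-bis(benzyloxy)abieta-8,11,13-triene | CC(C)c1c(Br)c2CC[C@H]3C(C)(C)CCC[C@]3(C)c2c(OCc2ccccc2)c1OCc1ccccc1 | intermediate
7 | 14-bromo-11,12-bis(benzyloxy)abieta-6,8,11,13-tetraene | CC(C)c1c(Br)c2C=C[C@H]3C(C)(C)CCC[C@]3(C)c2c(OCc2ccccc2)c1OCc1ccccc1 | intermediate
8 | 14-bromo-11,12-bis(benzyloxy)-6α,7α-epoxyabieta-8,11,13-triene | CC(C)c1c(Br)c2[C@@H]4O[C@@H]4[C@H]3C(C)(C)CCC[C@]3(C)c2c(OCc2ccccc2)c1OCc1ccccc1 | intermediate (not isolated)
9 | 14-bromo-11,12-bis(benzyloxy)-5α-abieta-8,11,13-trien-6-one (A/B trans) | CC(C)c1c(Br)c2CC(=O)[C@H]3C(C)(C)CCC[C@]3(C)c2c(OCc2ccccc2)c1OCc1ccccc1 | intermediate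
10 | 14-bromo-11,12-bis(benzyloxy)-5β-abieta-8,11,13-trien-6-one (A/B cis) | CC(C)c1c(Br)c2CC(=O)[C@@H]3C(C)(C)CCC[C@]3(C)c2c(OCc2ccccc2)c1OCc1ccccc1 | intermediate
11 | 3-ethoxycyclohex-2-en-1-one | CCOC1=CC(=O)CCC1 | starting material
12 | isopropylmagnesium chloride | CC(C)[Mg]Cl | starting material
13 | 3-(propan-2-yl)cyclohex-2-en-1-one | CC(C)C1=CC(=O)CCC1 | intermediate
14 | (R)-3-(propan-2-yl)cyclohex-2-en-1-ol | O[C@@H]1CCCC(C(C)C)=C1 | intermediate
15 | (1S,2R,6R)-6-(propan-2-yl)bicyclo[4.1.0]heptan-2-ol | O[C@@H]1CCC[C@]2(C(C)C)C[C@H]12 | intermediate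
16 | (1S,6R)-6-(propan-2-yl)bicyclo[4.1.0]heptan-2-one | O=C1CCC[C@]2(C(C)C)C[C@H]12 | intermediate
17 | (1S,6R)-6-(propan-2-yl)bicyclo[4.1.0]hept-2-en-2-yl trifluoromethanesulfonate | O=S(=O)(OC1=CCC[C@]2(C(C)C)C[C@H]12)C(F)(F)F | intermediate
18 | 4,4,5,5-tetramethyl-2-[(1R,6R)-6-(propan-2-yl)bicyclo[4.1.0]hept-2-en-2-yl]-1,3,2-dioxaborolane | CC1(C)OB(OC1(C)C)C1=CCC[C@]2(C(C)C)C[C@H]12 | intermediate
19 | 11,12-bis(benzyloxy)-14-[(1S,6R)-6-(propan-2-yl)bicyclo[4.1.0]hept-2-en-2-yl]-5β-abieta-8,11,13-trien-6-one | CC(C)c1c(C4=CCC[C@]5(C(C)C)C[C@H]45)c2CC(=O)[C@@H]3C(C)(C)CCC[C@]3(C)c2c(OCc2ccccc2)c1OCc1ccccc1 | intermediate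
20 | epoxy ketone: 19 with the C1′–C7′ epoxide anti to the cyclopropane CH2 | CC(C)c1c([C@]45O[C@H]4CC[C@]4(C(C)C)C[C@H]54)c2CC(=O)[C@@H]3C(C)(C)CCC[C@]3(C)c2c(OCc2ccccc2)c1OCc1ccccc1 | intermediate
21 | key-step precursor: C6 tert-butyldimethylsilyl enol ether (C6=C7) of 20, 5β-H | CC(C)c1c([C@]45O[C@H]4CC[C@]4(C(C)C)C[C@H]54)c2C=C(O[Si](C)(C)C(C)(C)C)[C@@H]3C(C)(C)CCC[C@]3(C)c2c(OCc2ccccc2)c1OCc1ccccc1 | intermediate
22 | spiro aldehyde: C6 silyl enol ether bearing at C14 the ring-contracted C1′(CHO) 4′-isopropylbicyclo[3.1.0]hexane, C14 syn to C6′ (boron-bound in the flask) | CC(C)c1c([C@]4(C=O)CC[C@]5(C(C)C)C[C@H]45)c2C=C(O[Si](C)(C)C(C)(C)C)[C@@H]3C(C)(C)CCC[C@]3(C)c2c(OCc2ccccc2)c1OCc1ccccc1 | intermediate (not isolated)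
23 | key-step product: hexacyclic 11,12-bis(benzyloxy) 6-ketone, ring D = C7–C8–C14–C1′–C7′, 7′-OH α (cis to C5′ across ring D), 7α-H, 5β-H, C14 syn to C6′ | CC(C)c1c2c3[C@H](C(=O)[C@@H]4C(C)(C)CCC[C@]4(C)c3c(OCc3ccccc3)c1OCc1ccccc1)[C@@H](O)[C@]21CC[C@]2(C(C)C)C[C@@H]21 | intermediate
24 | hexacyclic 11,12-dihydroxy 6-ketone (catechol of 23) | CC(C)c1c2c3[C@H](C(=O)[C@@H]4C(C)(C)CCC[C@]4(C)c3c(O)c1O)[C@@H](O)[C@]21CC[C@]2(C(C)C)C[C@@H]21 | intermediate
25 | hexacyclic 11,12-o-quinone (C7–H retained) | CC(C)C1=C2C(=C3C(=O)C1=O)[C@H](C(=O)[C@@H]4C(C)(C)CCC[C@]34C)[C@@H](O)[C@]21CC[C@]2(C(C)C)C[C@@H]21 | intermediate (not isolated)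
26 | CNP0178265.2, the 11-hydroxy-7,9(11),13-triene-6,12-dione quinone methide | CC(C)C1=C2C3=C(C(=O)[C@@H]4C(C)(C)CCC[C@]4(C)C3=C(O)C1=O)[C@@H](O)[C@]21CC[C@]2(C(C)C)C[C@@H]21 | target

**Step count and risks**

Total steps: 20. Longest linear sequence: 14 steps (steps 1–8, then 15–20); the boronate branch is 6 steps (9–14).

Most likely to fail, in order:

1. Step 18. The cationic centre at C1′ may be quenched by a 1,2-hydride shift from C7′ or by opening of the adjoining cyclopropane before the ring bond shifts, or the silyl enol ether may be lost to protodesilylation before the aldehyde exists. The fallback separates the two events; it sets out from 20 and returns at 23. Epoxy ketone 20, without the enol silane, is isomerised with methylaluminium bis(4-bromo-2,6-di-tert-butylphenoxide) in CH2Cl2 at −78 °C. This bulky aluminium Lewis acid is of the kind established for turning trisubstituted epoxides into aldehydes by alkyl shift, and its aryloxide ligands cannot add to the cation. The product is the keto aldehyde F1. The doubly activated C7 methylene of F1 then closes ring D in an amine-mediated intramolecular aldol (pyrrolidine, AcOH, THF, 0 °C). Under these reversible conditions the 7′-epimers should drain toward the isomer with the hydroxyl on the less hindered α side, which is 23.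

2. Step 15. Transmetalation at the doubly ortho-flanked arylpalladium bromide may be too slow, so that protodeboronation of the alkenyl boronate and hydrodebromination of 10 take over. The fallback replaces boron by zinc and reaches the alkenyl metal by another path; it sets out from 16 and 10 and returns at 19. Ketone 16 is condensed with 2,4,6-triisopropylbenzenesulfonyl hydrazide (THF, cat. HCl) to the trisylhydrazone F2. n-BuLi (2.2 equiv, THF, −78 → 0 °C) effects a Shapiro reaction on the methylene side to the alkenyllithium F3, which ZnCl2 converts into the alkenylzinc chloride F4. Negishi coupling of F4 with bromide 10 (Pd2(dba)3, XPhos, THF, 60 °C) gives 19. The organozinc tolerates the ketone and transmetalates faster than the boronate.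

3. Step 16. The arene stands perpendicular to the alkene and puts one ortho group over each alkene face, so oxygen transfer may go to the face syn to C6′; the product may also open under traces of acid. The fallback delivers the oxygen to the face opposite the one the electrophile prefers; it sets out from 19 and returns at 20. Treatment of 19 with NBS in THF/H2O at 0 °C forms the bromonium ion on the preferred face, and water opens it at tertiary C1′ from the other side to give the bromohydrin F5 (7′-Br syn to C6′, 1′-OH anti). K2CO3 in MeOH at 0 °C then closes the ring with inversion at C7′ to epoxide 20.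

**Further compounds**

F1 | step 18 | keto aldehyde: 11,12-bis(benzyloxy)-5β-abieta-8,11,13-trien-6-one bearing at C14 the C1′(CHO) 4′-isopropylbicyclo[3.1.0]hexane, C14 syn to C6′ | CC(C)c1c([C@]4(C=O)CC[C@]5(C(C)C)C[C@H]45)c2CC(=O)[C@@H]3C(C)(C)CCC[C@]3(C)c2c(OCc2ccccc2)c1OCc1ccccc1
F2 | step 15 | 2,4,6-triisopropylbenzenesulfonyl hydrazone of 16 (N–N syn to the C3 methylene) | CC(C)c1cc(C(C)C)c(S(=O)(=O)N/N=C2\CCC[C@]3(C(C)C)C[C@H]23)c(C(C)C)c1
F3 | step 15 | [6-(propan-2-yl)bicyclo[4.1.0]hept-2-en-2-yl]lithium, configured as 16 | [Li]C1=CCC[C@]2(C(C)C)C[C@H]12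
F4 | step 15 | chloro[6-(propan-2-yl)bicyclo[4.1.0]hept-2-en-2-yl]zinc, configured as 16 | Cl[Zn]C1=CCC[C@]2(C(C)C)C[C@H]12
F5 | step 16 | bromohydrin of 19: 1′-OH anti and 7′-Br syn to the cyclopropane CH2 | CC(C)c1c([C@]4(O)[C@H](Br)CC[C@]5(C(C)C)C[C@H]45)c2CC(=O)[C@@H]3C(C)(C)CCC[C@]3(C)c2c(OCc2ccccc2)c1OCc1ccccc1
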